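The diaryl ether is disconnected at the O–C6 bond of ring A. Because the C3 oxygen of ring A lies para to C6, a bis-phenolic benzophenone can be oxidised at an anode so that the ring B phenol oxygen attacks C6. This one operation forges the hindered C–O bond and closes a spiro benzofuranone onto a cyclohexadienone whose carbonyl oxygen is the later methoxy oxygen. Hydroxide then cuts the ketone–C6 bond, ring A rearomatises and the bridging carbon leaves as CO2. The precursor is a tetra-ortho-substituted benzophenone with free C3–OH (ring A) and free ortho OH (ring B), MOM on both oxygens that end as phenols and TBS on the benzylic oxygen.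

Key step: step 12

Numbering: in ring A, C1 carries CH2O, C3 carries OMe, C5 carries OH and C6 carries the diaryl ether oxygen; ring B is the 3-hydroxy-5-methylphenyl ring.

Remark on the chemistry: the target is achiral. The spiro carbon made in step 12 is a stereocentre, should form as a racemate and is removed again in step 13, so no stereocontrol is needed.

Remark on the design: ring A is differentiated at the phthalide stage and ring B only once the ketone is in place, each time through chelation or hydrogen bonding to a carbonyl group. The two ring B oxygens can therefore enter as identical allyl ethers, and no regioselective mono-protection of a brominated orcinol is needed. The C3 oxygen of ring A travels as a benzyl ether, orthogonal to allyl, MOM and TBS.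

Assumption: [3,5-bis(benzyloxy)phenyl]methanol (the benzylated, reduced form of 3,5-dihydroxybenzoic acid), orcinol and palmitic acid are bought.

Step 1
Reactants: 1 orcinol
Product: 2 1,3-bis(allyloxy)-5-methylbenzene
Conditions: allyl bromide (2.4 equiv), K2CO3, DMF, 60 °C
Reagents that add atoms: allyl bromide, C=CCBr
Why: Williamson ether synthesis on both phenoxides of the symmetric diol should give the bis-allyl ether with no selectivity question.

Step 2
Reactants: 2 1,3-bis(allyloxy)-5-methylbenzene
Product: 3 1,5-bis(allyloxy)-2-bromo-3-methylbenzene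
Conditions: NBS (1.0 equiv), MeCN, 0 °C, dark
Reagents that add atoms: N-bromosuccinimide, O=C1CCC(=O)N1Br
Why: Electrophilic aromatic bromination of a 3,5-dialkoxytoluene should occur next to the methyl group and para to one alkoxy group (two equivalent sites) rather than at the doubly flanked carbon between the oxygens, and far faster than any reaction at the allyl double bonds.

Step 3
Reactants: 4 [3,5-bis(benzyloxy)phenyl]methanol
Product: 5 [3,5-bis(benzyloxy)-2-bromophenyl]methanol
Conditions: NBS (1.0 equiv), CH2Cl2, 0 °C
Reagents that add atoms: N-bromosuccinimide, O=C1CCC(=O)N1Br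
Why: Electrophilic aromatic bromination of the 3,5-dialkoxybenzyl alcohol should take the position ortho to CH2OH and para to a benzyloxy group, the two such positions being equivalent.

Step 4
Reactants: 5 [3,5-bis(benzyloxy)-2-bromophenyl]methanol
Product: 8 5,7-bis(benzyloxy)phthalide, via dilithio species 6 (not isolated), via hydroxy acid 7 (not isolated)
Conditions: n-BuLi (2.2 equiv), THF, −78 °C; CO2 (g), −78 °C → rt; then 2 M HCl, rt
Reagents that add atoms: carbon dioxide, O=C=O
Why: Halogen–lithium exchange on the lithium alkoxide followed by carboxylation gives a 2-(hydroxymethyl)benzoic acid that should lactonise spontaneously on acidification to the five-membered phthalide.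

Step 5
Reactants: 8 5,7-bis(benzyloxy)phthalide
Product: 9 5-(benzyloxy)-7-hydroxyphthalide
Conditions: BCl3 (1.1 equiv), CH2Cl2, −78 °C; then H2O
Reagents that add atoms: none
Why: Chelation-controlled ether cleavage, in which boron bridges the lactone carbonyl and the C7 oxygen so that chloride should remove only the benzyl group next to the carbonyl while the C5 benzyl ether, which cannot chelate, stays.

Step 6
Reactants: 9 5-(benzyloxy)-7-hydroxyphthalide
Product: 10 5-(benzyloxy)-7-(methoxymethoxy)phthalide
Conditions: NaH, MOMCl, DMF, 0 °C → rt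
Reagents that add atoms: chloromethyl methyl ether, COCCl
Why: Williamson-type alkylation of the sodium phenoxide with MOMCl should protect the only free hydroxyl, the oxygen that ends as the C5 phenol of ring A.

Step 7
Reactants: 3 1,5-bis(allyloxy)-2-bromo-3-methylbenzene; 10 5-(benzyloxy)-7-(methoxymethoxy)phthalide
Product: 13 [2,4-bis(allyloxy)-6-methylphenyl][4-(benzyloxy)-2-(hydroxymethyl)-6-(methoxymethoxy)phenyl]methanone, via aryllithium 11 (not isolated), via lithium hemiketal alkoxide 12 (not isolated)
Conditions: 3, n-BuLi (1.0 equiv), THF, −78 °C; then 10, −78 → −40 °C; then aq. NH4Cl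
Reagents that add atoms: none
Why: Bromine–lithium exchange gives a 2,6-disubstituted aryllithium whose addition to the lactone carbonyl (nucleophilic acyl substitution with lactone opening) should stop at the tetrahedral lithium hemiketal at low temperature, so that one aryl group enters and the hydroxy ketone appears on work-up.

Step 8
Reactants: 13 [2,4-bis(allyloxy)-6-methylphenyl][4-(benzyloxy)-2-(hydroxymethyl)-6-(methoxymethoxy)phenyl]methanone
Product: 14 [2,4-bis(allyloxy)-6-methylphenyl][4-(benzyloxy)-2-{[(tert-butyldimethylsilyl)oxy]methyl}-6-(methoxymethoxy)phenyl]methanone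
Conditions: TBSCl, imidazole, DMF, rt
Reagents that add atoms: tert-butyldimethylsilyl chloride, CC(C)(C)[Si](C)(C)Cl
Why: Silylation of the primary hydroxyl, which exists only in the open hydroxy ketone form, should drain any hemiketal form (the protonated form of 12) and lock the ketone.

Step 9
Reactants: 14 [2,4-bis(allyloxy)-6-methylphenyl][4-(benzyloxy)-2-{[(tert-butyldimethylsilyl)oxy]methyl}-6-(methoxymethoxy)phenyl]methanone
Product: 15 [4-(benzyloxy)-2-{[(tert-butyldimethylsilyl)oxy]methyl}-6-(methoxymethoxy)phenyl](2,4-dihydroxy-6-methylphenyl)methanone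
Conditions: Pd(PPh3)4 (5 mol %), morpholine (6 equiv), THF, rt
Reagents that add atoms: none
Why: Tsuji–Trost deallylation, in which zerovalent palladium ionises both aryl allyl ethers and morpholine captures the allyl fragments, should leave the benzyl, MOM and silyl ethers untouched.

Step 10
Reactants: 15 [4-(benzyloxy)-2-{[(tert-butyldimethylsilyl)oxy]methyl}-6-(methoxymethoxy)phenyl](2,4-dihydroxy-6-methylphenyl)methanone
Product: 16 [4-(benzyloxy)-2-{[(tert-butyldimethylsilyl)oxy]methyl}-6-(methoxymethoxy)phenyl][2-hydroxy-4-(methoxymethoxy)-6-methylphenyl]methanone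
Conditions: MOMCl (1.1 equiv), i-Pr2NEt, CH2Cl2, 0 °C
Reagents that add atoms: chloromethyl methyl ether, COCCl
Why: The ortho hydroxyl of ring B is held in a hydrogen bond to the ketone, so base-mediated O-alkylation with one equivalent of MOMCl should occur only at the para hydroxyl.

Step 11
Reactants: 16 [4-(benzyloxy)-2-{[(tert-butyldimethylsilyl)oxy]methyl}-6-(methoxymethoxy)phenyl][2-hydroxy-4-(methoxymethoxy)-6-methylphenyl]methanone
Product: 17 [2-{[(tert-butyldimethylsilyl)oxy]methyl}-4-hydroxy-6-(methoxymethoxy)phenyl][2-hydroxy-4-(methoxymethoxy)-6-methylphenyl]methanone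
Conditions: H2 (1 atm), Pd/C, EtOAc, rt
Reagents that add atoms: none
Why: Heterogeneous hydrogenolysis should cleave the single aryl benzyl ether and free the C3 hydroxyl of ring A, while the hindered diaryl ketone, the acetals and the silyl ether persist under neutral conditions.

Step 12
Reactants: 17 [2-{[(tert-butyldimethylsilyl)oxy]methyl}-4-hydroxy-6-(methoxymethoxy)phenyl][2-hydroxy-4-(methoxymethoxy)-6-methylphenyl]methanone
Product: 18 rac-6'-{[(tert-butyldimethylsilyl)oxy]methyl}-2',6-bis(methoxymethoxy)-4-methyl-3H-spiro[1-benzofuran-2,1'-cyclohexa[2,5]diene]-3,4'-dione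
Conditions: undivided cell, graphite anode, Pt cathode, constant current (5 mA cm−2, 2.2 F mol−1), n-Bu4NBF4 (0.1 M), 2,6-lutidine (3 equiv), MeCN/(CF3)2CHOH 4:1, rt
Reagents that add atoms: none
Why: Anodic removal of two electrons from the para-hydroxyaryl ketone unit of ring A, with 2,6-lutidine taking up the protons, should give a phenoxonium ion (or, by stepwise electron transfer, the corresponding phenoxyl radical pair) whose charge is concentrated at C6, the carbon para to the C3 oxygen, and the ortho hydroxyl of ring B, which the carbonyl linker places directly over C6, adds to that carbon. The closest known reaction type is the oxidative phenol coupling of 2-hydroxybenzophenones to grisadienones with chemical one-electron oxidants, and anodic dearomatising spirocyclisation of para-substituted phenols by tethered oxygen nucleophiles is equally established. The one new ring, the furan-3-one, closes in a 5-exo-trig mode on the ipso carbon of the dienyl cation. The spiro carbon C6 is the only new stereocentre; no element controls it, it should form as a racemate, and this is harmless because step 13 destroys it. The selectivity needed is O–C instead of C–C coupling at C6 alone: no other ring A carbon is both para to the free hydroxyl and at the right distance for the ring B oxygen to close a five-membered ring, the C5 oxygen is masked as its MOM ether so that no ortho-quinoid route is open, and the weakly nucleophilic hexafluoroisopropanol medium at low substrate concentration should suppress solvent capture and intermolecular coupling.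

Step 13
Reactants: 18 rac-6'-{[(tert-butyldimethylsilyl)oxy]methyl}-2',6-bis(methoxymethoxy)-4-methyl-3H-spiro[1-benzofuran-2,1'-cyclohexa[2,5]diene]-3,4'-dione
Product: 19 2-[2-{[(tert-butyldimethylsilyl)oxy]methyl}-4-hydroxy-6-(methoxymethoxy)phenoxy]-4-(methoxymethoxy)-6-methylbenzoic acid
Conditions: 1 M NaOH, THF, 0 °C → rt; then 1 M HCl to pH 4, 0 °C
Reagents that add atoms: sodium hydroxide, [Na+].[OH-]
Why: Hydroxide adds to the non-enolisable furanone ketone and the adduct should fragment by C–C cleavage (retro-Claisen type) because the departing carbon is the para position of a dienone that becomes a phenolate, which erases the spiro stereocentre and leaves the carboxyl on ring B.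

Step 14
Reactants: 19 2-[2-{[(tert-butyldimethylsilyl)oxy]methyl}-4-hydroxy-6-(methoxymethoxy)phenoxy]-4-(methoxymethoxy)-6-methylbenzoic acid
Product: 20 3-{[(tert-butyldimethylsilyl)oxy]methyl}-5-(methoxymethoxy)-4-[3-(methoxymethoxy)-5-methylphenoxy]phenol
Conditions: Ag2CO3 (10 mol %), AcOH (5 mol %), DMSO, 120 °C
Reagents that add atoms: none
Why: Silver-catalysed protodecarboxylation of an ortho,ortho-disubstituted benzoic acid, in which the twisted carboxylate should extrude CO2 through an aryl silver species (monovalent silver) that acetic acid protonates.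

Step 15
Reactants: 20 3-{[(tert-butyldimethylsilyl)oxy]methyl}-5-(methoxymethoxy)-4-[3-(methoxymethoxy)-5-methylphenoxy]phenol
Product: 21 tert-butyl({5-methoxy-3-(methoxymethoxy)-2-[3-(methoxymethoxy)-5-methylphenoxy]phenyl}methoxy)dimethylsilane
Conditions: MeI, K2CO3, acetone, 40 °C
Reagents that add atoms: iodomethane, CI
Why: Williamson methylation of the only free phenol, the C3 oxygen of ring A that was the dienone carbonyl, should install the methoxy group.

Step 16
Reactants: 21 tert-butyl({5-methoxy-3-(methoxymethoxy)-2-[3-(methoxymethoxy)-5-methylphenoxy]phenyl}methoxy)dimethylsilane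
Product: 22 3-(hydroxymethyl)-2-(3-hydroxy-5-methylphenoxy)-5-methoxyphenol
Conditions: HCl (1.25 M in MeOH), MeOH, rt → 40 °C
Reagents that add atoms: none
Why: Acid-catalysed acetal exchange and silyl ether methanolysis should remove both MOM groups and the TBS group in one operation, the benzylic alcohol having no ortho or para oxygen donor strong enough to make it ionise.

Step 17
Reactants: 22 3-(hydroxymethyl)-2-(3-hydroxy-5-methylphenoxy)-5-methoxyphenol; 23 palmitic acid
Product: 24 betaethrin H
Conditions: PPh3, DIAD, THF, 0 °C → rt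
Reagents that add atoms: none
Why: Mitsunobu esterification, in which the carboxylic acid, far more acidic than the two phenols, is the pronucleophile that the betaine deprotonates, so the activated primary benzylic alcohol should be acylated chemoselectively (no stereocentre is involved).

Compound list
1 | orcinol (5-methylbenzene-1,3-diol) | Cc1cc(O)cc(O)c1 | starting material
2 | 1,3-bis(allyloxy)-5-methylbenzene | Cc1cc(OCC=C)cc(OCC=C)c1 | intermediate
3 | 1,5-bis(allyloxy)-2-bromo-3-methylbenzene | Cc1cc(OCC=C)cc(OCC=C)c1Br | intermediate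
4 | [3,5-bis(benzyloxy)phenyl]methanol | OCc1cc(OCc2ccccc2)cc(OCc2ccccc2)c1 | starting material
5 | [3,5-bis(benzyloxy)-2-bromophenyl]methanol | OCc1cc(OCc2ccccc2)cc(OCc2ccccc2)c1Br | intermediate
6 | lithium [3,5-bis(benzyloxy)-2-lithiophenyl]methanolate (dilithio species) | [Li]OCc1cc(OCc2ccccc2)cc(OCc2ccccc2)c1[Li] | intermediate (not isolated)
7 | 2,4-bis(benzyloxy)-6-(hydroxymethyl)benzoic acid (hydroxy acid) | OCc1cc(OCc2ccccc2)cc(OCc2ccccc2)c1C(=O)O | intermediate (not isolated)
8 | 5,7-bis(benzyloxy)phthalide [5,7-bis(benzyloxy)isobenzofuran-1(3H)-one] | O=C1OCc2cc(OCc3ccccc3)cc(OCc3ccccc3)c21 | intermediate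
9 | 5-(benzyloxy)-7-hydroxyphthalide | O=C1OCc2cc(OCc3ccccc3)cc(O)c21 | intermediate
10 | 5-(benzyloxy)-7-(methoxymethoxy)phthalide | O=C1OCc2cc(OCc3ccccc3)cc(OCOC)c21 | intermediate
11 | [2,4-bis(allyloxy)-6-methylphenyl]lithium (aryllithium) | [Li]c1c(C)cc(OCC=C)cc1OCC=C | intermediate (not isolated)
12 | lithium 1-[2,4-bis(allyloxy)-6-methylphenyl]-5-(benzyloxy)-7-(methoxymethoxy)-1,3-dihydroisobenzofuran-1-olate (lithium hemiketal alkoxide; racemic) | [Li]OC1(OCc2cc(OCc3ccccc3)cc(OCOC)c21)c1c(C)cc(OCC=C)cc1OCC=C | intermediate (not isolated)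
13 | [2,4-bis(allyloxy)-6-methylphenyl][4-(benzyloxy)-2-(hydroxymethyl)-6-(methoxymethoxy)phenyl]methanone | OCc1cc(OCc2ccccc2)cc(OCOC)c1C(=O)c1c(C)cc(OCC=C)cc1OCC=C | intermediate
14 | [2,4-bis(allyloxy)-6-methylphenyl][4-(benzyloxy)-2-{[(tert-butyldimethylsilyl)oxy]methyl}-6-(methoxymethoxy)phenyl]methanone | CC(C)(C)[Si](C)(C)OCc1cc(OCc2ccccc2)cc(OCOC)c1C(=O)c1c(C)cc(OCC=C)cc1OCC=C | intermediate
15 | [4-(benzyloxy)-2-{[(tert-butyldimethylsilyl)oxy]methyl}-6-(methoxymethoxy)phenyl](2,4-dihydroxy-6-methylphenyl)methanone | CC(C)(C)[Si](C)(C)OCc1cc(OCc2ccccc2)cc(OCOC)c1C(=O)c1c(C)cc(O)cc1O | intermediate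
16 | [4-(benzyloxy)-2-{[(tert-butyldimethylsilyl)oxy]methyl}-6-(methoxymethoxy)phenyl][2-hydroxy-4-(methoxymethoxy)-6-methylphenyl]methanone | CC(C)(C)[Si](C)(C)OCc1cc(OCc2ccccc2)cc(OCOC)c1C(=O)c1c(C)cc(OCOC)cc1O | intermediate
17 | [2-{[(tert-butyldimethylsilyl)oxy]methyl}-4-hydroxy-6-(methoxymethoxy)phenyl][2-hydroxy-4-(methoxymethoxy)-6-methylphenyl]methanone (key-step precursor) | COCOc1cc(O)cc(CO[Si](C)(C)C(C)(C)C)c1C(=O)c1c(C)cc(OCOC)cc1O | intermediate
18 | rac-6'-{[(tert-butyldimethylsilyl)oxy]methyl}-2',6-bis(methoxymethoxy)-4-methyl-3H-spiro[1-benzofuran-2,1'-cyclohexa[2,5]diene]-3,4'-dione (grisadienone; racemic at the spiro carbon) | COCOC1=CC(=O)C=C(CO[Si](C)(C)C(C)(C)C)C12Oc1cc(OCOC)cc(C)c1C2=O | intermediate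
19 | 2-[2-{[(tert-butyldimethylsilyl)oxy]methyl}-4-hydroxy-6-(methoxymethoxy)phenoxy]-4-(methoxymethoxy)-6-methylbenzoic acid | COCOc1cc(O)cc(CO[Si](C)(C)C(C)(C)C)c1Oc1cc(OCOC)cc(C)c1C(=O)O | intermediate
20 | 3-{[(tert-butyldimethylsilyl)oxy]methyl}-5-(methoxymethoxy)-4-[3-(methoxymethoxy)-5-methylphenoxy]phenol | COCOc1cc(O)cc(CO[Si](C)(C)C(C)(C)C)c1Oc1cc(C)cc(OCOC)c1 | intermediate
21 | tert-butyl({5-methoxy-3-(methoxymethoxy)-2-[3-(methoxymethoxy)-5-methylphenoxy]phenyl}methoxy)dimethylsilane | COCOc1cc(OC)cc(CO[Si](C)(C)C(C)(C)C)c1Oc1cc(C)cc(OCOC)c1 | intermediate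
22 | 3-(hydroxymethyl)-2-(3-hydroxy-5-methylphenoxy)-5-methoxyphenol | OCc1cc(OC)cc(O)c1Oc1cc(C)cc(O)c1 | intermediate
23 | palmitic acid (hexadecanoic acid) | CCCCCCCCCCCCCCCC(=O)O | starting material
24 | betaethrin H ([3-hydroxy-2-(3-hydroxy-5-methylphenoxy)-5-methoxyphenyl]methyl hexadecanoate; achiral) | CCCCCCCCCCCCCCCC(=O)OCc1cc(OC)cc(O)c1Oc1cc(C)cc(O)c1 | target

Total step count: 17 (steps 1–2 for ring B, steps 3–6 for ring A, steps 7–17 after convergence).
Longest linear sequence: 15 steps (4 → 24 through steps 3–17).

Steps most likely to fail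

1. Step 12 (anodic spirocyclisation). Intermolecular radical coupling, over-oxidation at the electrode or solvent capture of the cation may outrun the intramolecular attack on the congested ipso carbon. Fallback: the ether bond is made intermolecularly, setting out from phthalide 10. Aminolysis with Me(MeO)NH·HCl/Me3Al should give the Weinreb amide F1, silylation (TBSCl, imidazole) its silyl ether F2 and reduction with i-Bu2AlH the aldehyde F3. Baeyer–Villiger oxidation (mCPBA, NaHCO3, CH2Cl2) of this electron-rich aldehyde should give the aryl formate F4, and methanolysis (K2CO3, MeOH) frees the hindered phenol F5, which now carries oxygen at C6. Commercial 3-bromo-5-methylphenol is protected (MOMCl, i-Pr2NEt) as the aryl bromide F6. Ullmann coupling of F5 with F6 (CuI, picolinic acid, K3PO4, DMSO, 90 °C) should give the diaryl ether F7, and hydrogenolysis of its benzyl ether (H2, Pd/C) comes back to the route at phenol 20.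

2. Step 7 (aryllithium opening of the phthalide). The hindered aryllithium may deprotonate the lactone CH2 instead of adding, the addition between two ortho-substituted partners may stall, or the ortho-allyloxy aryllithium may cyclise onto its own allyl group if the mixture has to be warmed. Fallback: the two rings are joined at the aldehyde oxidation level and the ketone is made afterwards. Setting out from phthalide 10, the aldehyde F3 is prepared as above (through F1 and F2). Aryllithium 11, generated from 3, should add to it at −78 °C to give the racemic diarylmethanol F8, and oxidation with Dess–Martin periodinane comes back to the route at ketone 14.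

3. Step 14 (protodecarboxylation). Silver may oxidise the free electron-rich phenol at 120 °C, or the acetal and silyl groups may be lost thermally, before CO2 is extruded. Fallback: the phenol is capped first and the carboxyl is removed afterwards. Setting out from acid 19, exhaustive methylation (MeI, K2CO3, DMF) should give the methyl ester methyl ether F9. SN2 demethylation of the hindered ester (NaSEt, DMF, 60 °C) gives the methoxy acid F10, and copper-mediated protodecarboxylation (Cu2O, 1,10-phenanthroline, NMP/quinoline, 170 °C) comes back to the route at methyl ether 21.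

Further compounds
F1 | step 12 | 4-(benzyloxy)-2-(hydroxymethyl)-N-methoxy-6-(methoxymethoxy)-N-methylbenzamide | CON(C)C(=O)c1c(CO)cc(OCc2ccccc2)cc1OCOC
F2 | step 12 | 4-(benzyloxy)-2-{[(tert-butyldimethylsilyl)oxy]methyl}-N-methoxy-6-(methoxymethoxy)-N-methylbenzamide | CON(C)C(=O)c1c(CO[Si](C)(C)C(C)(C)C)cc(OCc2ccccc2)cc1OCOC
F3 | step 12 | 4-(benzyloxy)-2-{[(tert-butyldimethylsilyl)oxy]methyl}-6-(methoxymethoxy)benzaldehyde | O=Cc1c(CO[Si](C)(C)C(C)(C)C)cc(OCc2ccccc2)cc1OCOC
F4 | step 12 | 4-(benzyloxy)-2-{[(tert-butyldimethylsilyl)oxy]methyl}-6-(methoxymethoxy)phenyl formate | O=COc1c(CO[Si](C)(C)C(C)(C)C)cc(OCc2ccccc2)cc1OCOC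
F5 | step 12 | 4-(benzyloxy)-2-{[(tert-butyldimethylsilyl)oxy]methyl}-6-(methoxymethoxy)phenol | Oc1c(CO[Si](C)(C)C(C)(C)C)cc(OCc2ccccc2)cc1OCOC
F6 | step 12 | 1-bromo-3-(methoxymethoxy)-5-methylbenzene | COCOc1cc(C)cc(Br)c1
F7 | step 12 | {[5-(benzyloxy)-3-(methoxymethoxy)-2-[3-(methoxymethoxy)-5-methylphenoxy]phenyl]methoxy}(tert-butyl)dimethylsilane | COCOc1cc(OCc2ccccc2)cc(CO[Si](C)(C)C(C)(C)C)c1Oc1cc(C)cc(OCOC)c1
F8 | step 7 | rac-[2,4-bis(allyloxy)-6-methylphenyl][4-(benzyloxy)-2-{[(tert-butyldimethylsilyl)oxy]methyl}-6-(methoxymethoxy)phenyl]methanol | CC(C)(C)[Si](C)(C)OCc1cc(OCc2ccccc2)cc(OCOC)c1C(O)c1c(C)cc(OCC=C)cc1OCC=C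
F9 | step 14 | methyl 2-[2-{[(tert-butyldimethylsilyl)oxy]methyl}-4-methoxy-6-(methoxymethoxy)phenoxy]-4-(methoxymethoxy)-6-methylbenzoate | COCOc1cc(OC)cc(CO[Si](C)(C)C(C)(C)C)c1Oc1cc(OCOC)cc(C)c1C(=O)OC
F10 | step 14 | 2-[2-{[(tert-butyldimethylsilyl)oxy]methyl}-4-methoxy-6-(methoxymethoxy)phenoxy]-4-(methoxymethoxy)-6-methylbenzoic acid | COCOc1cc(OC)cc(CO[Si](C)(C)C(C)(C)C)c1Oc1cc(OCOC)cc(C)c1C(=O)O
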